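**Retrosynthetic overview** (eudesmane numbering: C3 ester carbon, C4 tertiary carbinol, C5/C10 ring fusion, C8 ketone, C11 side-chain carbinol)

1. Ester C–O: target ⇒ decalin triol + (2S,3R)-2,3-dimethyloxirane-2-carboxylic acid (Sharpless epoxidation of (E)-2-methylbut-2-en-1-ol, then oxidation).
2. Ring-B enone with its carbinol ⇒ C8 ketone + acetone (aldol, then dehydrogenation); cis-3,4-diol ⇒ C3=C4 alkene (OsO4 from the face opposite the angular methyl).
3. Ring A, closed last: C3–C4 by reductive coupling of an aldehyde with a methyl ketone (McMurry).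
4. Key bond C1–C10: conjugate addition of a homoenolate equivalent (acetal Grignard, nucleophilic carbon β to a masked aldehyde) to the enone β-carbon of (1R,5R)-verbenone; the pinane bridge sets the quaternary centre.
5. Ring order: ring B is the six-membered ring of verbenone, unveiled by cyclobutane cleavage with C5 already set; ring A follows.

Assumption: the acyl group is read from the SMILES as the cis-dimethyl (tiglic-acid-derived) epoxide, (2S,3R); (1R,5R)-(+)-verbenone (also one step from (+)-α-pinene) and (E)-2-methylbut-2-en-1-ol are bought.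

**Route**

Step 1
Reactants: 1 (1R,5R)-4,6,6-trimethylbicyclo[3.1.1]hept-3-en-2-one ((+)-verbenone); 2 2-(2-bromoethyl)-1,3-dioxane
Product: 4 (1R,4R,5R)-4-[2-(1,3-dioxan-2-yl)ethyl]-4,6,6-trimethylbicyclo[3.1.1]heptan-2-one, via Grignard reagent 3 (not isolated)
Conditions: Mg, THF, 25 °C; then 1, CuBr·SMe2 (10 mol%), THF, −40 → 0 °C; aq. NH4Cl
Reagents that add atoms: none
Why: Copper-catalysed 1,4-addition of Stowell's acetal Grignard, a homoenolate equivalent whose nucleophilic carbon is β to a masked aldehyde, to the enone β-carbon joins two carbons that are both normally electrophilic and builds the quaternary centre; the organocopper adds anti to the gem-dimethyl bridge, which gives the 4R configuration.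

Step 2
Reactants: 4 (1R,4R,5R)-4-[2-(1,3-dioxan-2-yl)ethyl]-4,6,6-trimethylbicyclo[3.1.1]heptan-2-one
Product: 7 (3R,4S)-3-methyl-3-(3-oxopropyl)-4-(prop-1-en-2-yl)cyclohexan-1-one, via tertiary chloride 5 (not isolated), via isopropenyl acetal 6 (not isolated)
Conditions: HCl (g), CH2Cl2, 0 °C; then DBU, PhMe, 80 °C; then 2 M aq. HCl, THF, 25 °C
Reagents that add atoms: water (O)
Why: Acid-triggered retro-Prins-type cleavage of the strained cyclobutane bond next to the protonated ketone gives a tertiary chloride, E2 loss of HCl from a methyl group (the ring hydrogen is shielded by the quaternary centre) gives the isopropenyl group and aqueous acid then hydrolyses the acetal; neither stereocentre is involved, so the two carbon arms stay trans.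

Step 3
Reactants: 7 (3R,4S)-3-methyl-3-(3-oxopropyl)-4-(prop-1-en-2-yl)cyclohexan-1-one
Product: 8 (3R,4R)-4-acetyl-3-methyl-3-(3-oxopropyl)cyclohexan-1-one
Conditions: O3, CH2Cl2, −78 °C; Me2S, −78 → 20 °C; used at once
Reagents that add atoms: ozone (O=[O+][O-])
Why: Ozonolysis with reductive work-up turns the 1,1-disubstituted alkene into the methyl ketone under neutral conditions, so the centre α to the new ketone is not epimerised.

Step 4
Reactants: 8 (3R,4R)-4-acetyl-3-methyl-3-(3-oxopropyl)cyclohexan-1-one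
Product: 9 (4aR,8aR)-5,8a-dimethyl-3,4,4a,7,8,8a-hexahydronaphthalen-2(1H)-one
Conditions: TiCl3(DME)1.5, Zn–Cu couple, DME, reflux, slow addition of 8 (high dilution)
Reagents that add atoms: none
Why: McMurry coupling – the titanium-bound ketyl of the aldehyde adds to the methyl ketone held next to it on the trans-diequatorial arms (two carbonyl carbons, both normally electrophilic) and deoxygenation gives the trisubstituted ring-A alkene with the trans ring fusion already fixed; the ring ketone could only give an anti-Bredt alkene and is kept out by slow addition.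

Step 5
Reactants: 9 (4aR,8aR)-5,8a-dimethyl-3,4,4a,7,8,8a-hexahydronaphthalen-2(1H)-one; 10 acetone
Product: 12 (4aR,8aR)-3-(2-hydroxypropan-2-yl)-5,8a-dimethyl-3,4,4a,7,8,8a-hexahydronaphthalen-2(1H)-one (both C3 epimers), via lithium enolate 11 (not isolated)
Conditions: LDA, THF, −78 °C; then acetone, −78 °C; aq. NH4Cl
Reagents that add atoms: none
Why: Kinetic deprotonation on the side away from the quaternary carbon and aldol addition of the lithium enolate to acetone; the new α-centre is not controlled and need not be, because it becomes sp2 in step 6.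

Step 6
Reactants: 12 (4aR,8aR)-3-(2-hydroxypropan-2-yl)-5,8a-dimethyl-3,4,4a,7,8,8a-hexahydronaphthalen-2(1H)-one
Product: 13 (4aR,8aR)-3-(2-hydroxypropan-2-yl)-5,8a-dimethyl-4a,7,8,8a-tetrahydronaphthalen-2(1H)-one
Conditions: IBX, 4-methoxypyridine N-oxide, DMSO, 25 °C
Reagents that add atoms: none
Why: IBX α,β-dehydrogenation of the ketone (Nicolaou conditions) can only occur towards the carbon that has β-hydrogens, since the other α-carbon adjoins the quaternary centre, and gives the conjugated enone without touching the isolated alkene or the tertiary alcohol.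

Step 7
Reactants: 13 (4aR,8aR)-3-(2-hydroxypropan-2-yl)-5,8a-dimethyl-4a,7,8,8a-tetrahydronaphthalen-2(1H)-one
Product: 14 (4aR,5S,6R,8aR)-5,6-dihydroxy-3-(2-hydroxypropan-2-yl)-5,8a-dimethyl-4a,5,6,7,8,8a-hexahydronaphthalen-2(1H)-one
Conditions: OsO4 (2 mol%), NMO, acetone/H2O, 0 → 20 °C
Reagents that add atoms: osmium tetroxide (O=[Os](=O)(=O)=O); N-methylmorpholine N-oxide (C[N+]1([O-])CCOCC1); water (O)
Why: Upjohn dihydroxylation – OsO4 attacks the electron-rich trisubstituted alkene in preference to the enone and adds both oxygens syn from the face opposite the axial angular methyl, which sets the secondary (6R) and tertiary (5S) carbinol centres.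

Step 8
Reactants: 15 (E)-2-methylbut-2-en-1-ol
Product: 16 [(2R,3R)-2,3-dimethyloxiran-2-yl]methanol
Conditions: Ti(OiPr)4 (5 mol%), D-(−)-diisopropyl tartrate (6 mol%), t-BuOOH, 4 Å MS, CH2Cl2, −20 °C
Reagents that add atoms: tert-butyl hydroperoxide (CC(C)(C)OO)
Why: Katsuki–Sharpless asymmetric epoxidation of an E-allylic alcohol; the unnatural D-(−)-tartrate ligand directs oxygen to the alkene face that gives the (2R,3R)-epoxy alcohol.

Step 9
Reactants: 16 [(2R,3R)-2,3-dimethyloxiran-2-yl]methanol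
Product: 17 (2S,3R)-2,3-dimethyloxirane-2-carboxylic acid
Conditions: TEMPO (20 mol%), PhI(OAc)2, MeCN/H2O, 0 → 20 °C
Reagents that add atoms: water (O)
Why: TEMPO/PhI(OAc)2 oxidation in aqueous acetonitrile takes the primary alcohol through the aldehyde hydrate to the acid under conditions that leave the epoxide intact; the descriptor at C2 changes to S only through the CIP priorities.

Step 10
Reactants: 14 (4aR,5S,6R,8aR)-5,6-dihydroxy-3-(2-hydroxypropan-2-yl)-5,8a-dimethyl-4a,5,6,7,8,8a-hexahydronaphthalen-2(1H)-one; 17 (2S,3R)-2,3-dimethyloxirane-2-carboxylic acid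
Product: 19 (1S,2R,4aR,8aR)-1-hydroxy-7-(2-hydroxypropan-2-yl)-1,4a-dimethyl-6-oxo-1,2,3,4,4a,5,6,8a-octahydronaphthalen-2-yl (2S,3R)-2,3-dimethyloxirane-2-carboxylate, via mixed anhydride 18 (not isolated)
Conditions: 17, 2,4,6-trichlorobenzoyl chloride, Et3N, THF, 20 °C; then 14, DMAP, PhMe, 40 °C
Reagents that add atoms: none
Why: Yamaguchi esterification – the mixed anhydride acylates the only secondary hydroxyl under DMAP catalysis while the two tertiary hydroxyls are inert, and no stereocentre is touched.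

**Compound list**

1 | (1R,5R)-4,6,6-trimethylbicyclo[3.1.1]hept-3-en-2-one ((+)-verbenone) | CC1=CC(=O)[C@@H]2C[C@H]1C2(C)C | starting material
2 | 2-(2-bromoethyl)-1,3-dioxane | BrCCC1OCCCO1 | starting material
3 | bromo[2-(1,3-dioxan-2-yl)ethyl]magnesium | Br[Mg]CCC1OCCCO1 | intermediate
4 | (1R,4R,5R)-4-[2-(1,3-dioxan-2-yl)ethyl]-4,6,6-trimethylbicyclo[3.1.1]heptan-2-one | C[C@@]1(CCC3OCCCO3)CC(=O)[C@@H]2C[C@H]1C2(C)C | intermediate
5 | (3R,4R)-4-(2-chloropropan-2-yl)-3-[2-(1,3-dioxan-2-yl)ethyl]-3-methylcyclohexan-1-one | C[C@@]1(CCC2OCCCO2)CC(=O)CC[C@H]1C(C)(C)Cl | intermediate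
6 | (3R,4S)-3-[2-(1,3-dioxan-2-yl)ethyl]-3-methyl-4-(prop-1-en-2-yl)cyclohexan-1-one | C[C@@]1(CCC2OCCCO2)CC(=O)CC[C@H]1C(C)=C | intermediate
7 | (3R,4S)-3-methyl-3-(3-oxopropyl)-4-(prop-1-en-2-yl)cyclohexan-1-one | C[C@@]1(CCC=O)CC(=O)CC[C@H]1C(C)=C | intermediate
8 | (3R,4R)-4-acetyl-3-methyl-3-(3-oxopropyl)cyclohexan-1-one | C[C@@]1(CCC=O)CC(=O)CC[C@H]1C(C)=O | intermediate
9 | (4aR,8aR)-5,8a-dimethyl-3,4,4a,7,8,8a-hexahydronaphthalen-2(1H)-one | C[C@]12CCC=C(C)[C@@H]1CCC(=O)C2 | intermediate
10 | acetone | CC(C)=O | starting material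
11 | lithium (4aR,8aR)-5,8a-dimethyl-1,4,4a,7,8,8a-hexahydronaphthalen-2-olate | C[C@]12CCC=C(C)[C@@H]1CC=C(O[Li])C2 | intermediate
12 | (4aR,8aR)-3-(2-hydroxypropan-2-yl)-5,8a-dimethyl-3,4,4a,7,8,8a-hexahydronaphthalen-2(1H)-one (C3 epimers) | C[C@]12CCC=C(C)[C@@H]1CC(C(C)(C)O)C(=O)C2 | intermediate
13 | (4aR,8aR)-3-(2-hydroxypropan-2-yl)-5,8a-dimethyl-4a,7,8,8a-tetrahydronaphthalen-2(1H)-one | C[C@]12CCC=C(C)[C@@H]1C=C(C(C)(C)O)C(=O)C2 | intermediate
14 | (4aR,5S,6R,8aR)-5,6-dihydroxy-3-(2-hydroxypropan-2-yl)-5,8a-dimethyl-4a,5,6,7,8,8a-hexahydronaphthalen-2(1H)-one | O[C@@H]1CC[C@]2(C)CC(=O)C(C(C)(C)O)=C[C@H]2[C@]1(C)O | intermediate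
15 | (E)-2-methylbut-2-en-1-ol | C/C=C(\C)CO | starting material
16 | [(2R,3R)-2,3-dimethyloxiran-2-yl]methanol | C[C@H]1O[C@]1(C)CO | intermediate
17 | (2S,3R)-2,3-dimethyloxirane-2-carboxylic acid | C[C@H]1O[C@]1(C)C(=O)O | intermediate
18 | (2S,3R)-2,3-dimethyloxirane-2-carboxylic 2,4,6-trichlorobenzoic anhydride | C[C@H]1O[C@]1(C)C(=O)OC(=O)c1c(Cl)cc(Cl)cc1Cl | intermediate
19 | (1S,2R,4aR,8aR)-1-hydroxy-7-(2-hydroxypropan-2-yl)-1,4a-dimethyl-6-oxo-1,2,3,4,4a,5,6,8a-octahydronaphthalen-2-yl (2S,3R)-2,3-dimethyloxirane-2-carboxylate | C[C@H]1O[C@]1(C)C(=O)O[C@@H]1CC[C@]2(C)CC(=O)C(C(C)(C)O)=C[C@H]2[C@]1(C)O | target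

**Step count and risks**

Total steps: 10 (steps 1–7 to triol 14, steps 8–9 to acid 17, step 10 coupling). Longest linear sequence: 8 steps (steps 1–7 and 10).

The three steps most likely to fail:

Step 2. The acetal has to survive dry HCl, and HCl loss must go to the isopropenyl rather than the isopropylidene isomer. The fallback sets out from 1 and comes back at 8, carrying the three-carbon arm as an alkene that acid cannot touch. CuBr·SMe2-catalysed addition of but-3-enylmagnesium bromide to 1 gives (1R,4R,5R)-4-(but-3-en-1-yl)-4,6,6-trimethylbicyclo[3.1.1]heptan-2-one F1. Dry HCl opens it to (3R,4R)-3-(but-3-en-1-yl)-4-(2-chloropropan-2-yl)-3-methylcyclohexan-1-one F2, and DBU gives (3R,4S)-3-(but-3-en-1-yl)-3-methyl-4-(prop-1-en-2-yl)cyclohexan-1-one F3. Ozonolysis (O3; Me2S) of both alkenes at once then gives 8.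

Step 4. Low-valent titanium may also reduce or couple the free ring ketone, and the acetyl-bearing centre may epimerise at reflux. The fallback sets out from 8 and comes back at 9. SmI2 in THF at −78 °C reduces only the aldehyde, and its ketyl closes on the neighbouring methyl ketone to the cis-diol (4aR,8aR)-5,6-dihydroxy-5,8a-dimethyloctahydronaphthalen-2(1H)-one F4 (either cis-diol serves). Thiocarbonyldiimidazole converts it to the cyclic 5,6-thiocarbonate of this diol F5, and P(OMe)3 at 110 °C (Corey–Winter elimination) gives 9.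

Step 10. A hindered axial secondary alcohol next to a tertiary carbinol has to be acylated by an α-branched epoxy acid. The fallback sets out from 14 and comes back at 19. Acylation with (E)-2-methylbut-2-enoyl chloride (pyridine, DMAP) gives (1S,2R,4aR,8aR)-1-hydroxy-7-(2-hydroxypropan-2-yl)-1,4a-dimethyl-6-oxo-1,2,3,4,4a,5,6,8a-octahydronaphthalen-2-yl (2E)-2-methylbut-2-enoate F6. The tiglate is then epoxidised last under catalyst control (Shi ketone of the enantiomeric series that gives the (2S,3R)-epoxide, Oxone, buffered MeCN/H2O), leaving the more hindered, more electron-poor ring enone.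

**Further compounds**

F1 | step 2 | (1R,4R,5R)-4-(but-3-en-1-yl)-4,6,6-trimethylbicyclo[3.1.1]heptan-2-one | C[C@@]1(CCC=C)CC(=O)[C@@H]2C[C@H]1C2(C)C
F2 | step 2 | (3R,4R)-3-(but-3-en-1-yl)-4-(2-chloropropan-2-yl)-3-methylcyclohexan-1-one | C[C@@]1(CCC=C)CC(=O)CC[C@H]1C(C)(C)Cl
F3 | step 2 | (3R,4S)-3-(but-3-en-1-yl)-3-methyl-4-(prop-1-en-2-yl)cyclohexan-1-one | C[C@@]1(CCC=C)CC(=O)CC[C@H]1C(C)=C
F4 | step 4 | (4aR,8aR)-5,6-dihydroxy-5,8a-dimethyloctahydronaphthalen-2(1H)-one (cis-5,6-diol) | C[C@]12CCC(O)C(C)(O)[C@@H]1CCC(=O)C2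
F5 | step 4 | cyclic 5,6-thiocarbonate of (4aR,8aR)-5,6-dihydroxy-5,8a-dimethyloctahydronaphthalen-2(1H)-one | C[C@]12CCC3OC(=S)OC3(C)[C@@H]1CCC(=O)C2
F6 | step 10 | (1S,2R,4aR,8aR)-1-hydroxy-7-(2-hydroxypropan-2-yl)-1,4a-dimethyl-6-oxo-1,2,3,4,4a,5,6,8a-octahydronaphthalen-2-yl (2E)-2-methylbut-2-enoate | C/C=C(\C)C(=O)O[C@@H]1CC[C@]2(C)CC(=O)C(C(C)(C)O)=C[C@H]2[C@]1(C)O
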